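The trimer is cut at the C4–O–C4 ether and the C4–C8 interflavan bond into three 2,3-cis flavan units; the upper two come from one de novo epicatechin building block. Its pyran ring C is closed at O1–C8a: ring A, with O1, O5 and O7 mutually meta, is mapped onto 1,3,5-trifluorobenzene, whose last fluorine (future C8a, ortho to the C4a side chain) is displaced by the C2 alkoxide. In one operation a chelation-controlled aryl Grignard addition sets C2 and the resulting alkoxide cyclizes by 6-exo SNAr. The precursor is an open-chain α-MOM-oxy aldehyde carrying a 2,4-bis(benzyloxy)-6-fluorobenzyl group.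

Key step: step 5

Remark: the target is read as epicatechin-(4β→8)-epicatechin-(4β→O→4)-ent-epicatechin, the lowest unit being all-cis (2S,3S,4S); (+)-epicatechin and methyl (R)-glycidate are taken as purchasable.

Step 1
Reactants: 1 1,3,5-trifluorobenzene
Product: 2 1,3-bis(benzyloxy)-5-fluorobenzene
Conditions: BnOH (2.1 equiv), NaH, NMP, rt then 100 °C (sealed vessel)
Reagents that add atoms: benzyl alcohol, OCc1ccccc1
Why: Twofold SNAr on the symmetric trifluoroarene, each substitution activated by the remaining meta fluorines; the third is much slower, so the reaction should stop at the monofluoride.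

Step 2
Reactants: 2 1,3-bis(benzyloxy)-5-fluorobenzene; 3 methyl (R)-glycidate
Product: 6 methyl (2R)-3-[2,4-bis(benzyloxy)-6-fluorophenyl]-2-hydroxypropanoate, via aryllithium 4 (not isolated), via arylmagnesium bromide 5 (not isolated)
Conditions: n-BuLi, THF, −78 °C; MgBr2·OEt2, −78 → −40 °C; CuBr·SMe2 (10 mol%), then 3, −40 → −10 °C; H2O
Reagents that add atoms: none
Why: Fluorine-directed ortho-lithiation at the most acidic C–H (flanked by F and OBn), transmetalation and copper-catalysed SN2 opening of the glycidate at its CH2 terminus; the stereocenter of 3 is untouched and becomes C3 of the flavan.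

Step 3
Reactants: 6 methyl (2R)-3-[2,4-bis(benzyloxy)-6-fluorophenyl]-2-hydroxypropanoate
Product: 7 methyl (2R)-3-[2,4-bis(benzyloxy)-6-fluorophenyl]-2-(methoxymethoxy)propanoate
Conditions: MOMCl, i-Pr2NEt, CH2Cl2, 0 °C → rt
Reagents that add atoms: chloromethyl methyl ether, COCCl
Why: MOM ether formation under amine base does not epimerize the α-stereocenter and installs the chelating, base-stable cap on O3.

Step 4
Reactants: 7 methyl (2R)-3-[2,4-bis(benzyloxy)-6-fluorophenyl]-2-(methoxymethoxy)propanoate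
Product: 8 (2R)-3-[2,4-bis(benzyloxy)-6-fluorophenyl]-2-(methoxymethoxy)propanal
Conditions: i-Bu2AlH (1.1 equiv), toluene, −78 °C; aq. potassium sodium tartrate; used crude
Reagents that add atoms: none
Why: Low-temperature i-Bu2AlH reduction of an α-alkoxy ester stops at the aldehyde through the chelated tetrahedral aluminate.

Step 5
Reactants: 8 (2R)-3-[2,4-bis(benzyloxy)-6-fluorophenyl]-2-(methoxymethoxy)propanal; 9 4-bromo-1,2-bis(benzyloxy)benzene
Product: 12 (2R,3R)-5,7-bis(benzyloxy)-2-[3,4-bis(benzyloxy)phenyl]-3-(methoxymethoxy)chromane (3-O-MOM-tetra-O-benzyl-epicatechin), via aryl Grignard 10 (not isolated), via bromomagnesium alkoxide 11 (not isolated)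
Conditions: 9, Mg, THF, rt; added to 8 and MgBr2·OEt2, toluene, −78 °C; then t-BuOK, 18-crown-6, DMF, −78 → 70 °C; H2O
Reagents that add atoms: none
Why: Grignard reagent 10 adds to aldehyde 8 held in a five-membered MgBr2 chelate between the carbonyl and MOM oxygens, attacking the face anti to the benzylic CH2 group, and after addition of t-BuOK the alkoxide oxygen of 11 attacks the fluorine-bearing ring carbon ortho to the side chain and expels fluoride by addition–elimination (SNAr). The closest known reaction types are the chelation-controlled Grignard addition to α-alkoxy aldehydes and the intramolecular alkoxide SNAr on 3,5-dialkoxyfluorobenzenes, a known closure of flavan pyran rings, here run in one flask. Ring C closes in the 6-exo-trig mode by forming O1–C8a. C2 is the only new stereocenter: the magnesium chelate relays the configuration of C3 to give the syn (2,3-cis) adduct, and C2 is kept in the closure because its C–O bond is never broken. The step needs chemoselective O-arylation by O1, secured by the MOM cap on O3, and needs no regiocontrol on ring A because only one fluorine is left, activated inductively by the two meta benzyloxy groups; the minor anti adduct would give the separable 2,3-trans isomer.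

Step 6
Reactants: 12 3-O-MOM-tetra-O-benzyl-epicatechin
Product: 13 5,7,3′,4′-tetra-O-benzyl-(−)-epicatechin [(2R,3R)-5,7-bis(benzyloxy)-2-[3,4-bis(benzyloxy)phenyl]chroman-3-ol]
Conditions: aq. HCl (cat.), MeOH/THF, 45 °C
Reagents that add atoms: none
Why: Acid-catalysed acetal exchange with methanol removes the MOM group while benzyl ethers and both stereocenters are stable to dilute acid.

Step 7
Reactants: 13 5,7,3′,4′-tetra-O-benzyl-(−)-epicatechin
Product: 14 4β-(2-ethoxyethoxy)-5,7,3′,4′-tetra-O-benzylepicatechin [(2R,3R,4S); 4-O trans to 3-OH]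
Conditions: DDQ, 2-ethoxyethanol, CH2Cl2, rt
Reagents that add atoms: 2-ethoxyethanol, CCOCCO
Why: DDQ abstracts hydride from the doubly oxygen-activated benzylic C4 and the cation is captured by the alcohol on the face anti to the axial 3-OH, the known benzylic oxidation of benzylated flavan-3-ols.

Step 8
Reactants: 14 4β-(2-ethoxyethoxy)-5,7,3′,4′-tetra-O-benzylepicatechin (one portion)
Product: 15 4β-(benzylsulfanyl)-5,7,3′,4′-tetra-O-benzylepicatechin (C4–S trans to 3-OH)
Conditions: BnSH (5 equiv), BF3·OEt2, CH2Cl2, −78 → −30 °C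
Reagents that add atoms: benzyl mercaptan, SCc1ccccc1
Why: Lewis-acid ionization of the C4 ether and capture of the benzylic cation by the soft thiol anti to the 3-OH gives the 4β-thioether, a latent C4 donor that is inert to hard Lewis acids.

Step 9
Reactants: 14 4β-(2-ethoxyethoxy)-5,7,3′,4′-tetra-O-benzylepicatechin (second portion)
Product: 16 8-bromo-4β-(2-ethoxyethoxy)-5,7,3′,4′-tetra-O-benzylepicatechin
Conditions: NBS (1.05 equiv), CH2Cl2, −78 → −20 °C
Reagents that add atoms: N-bromosuccinimide, BrN1C(=O)CCC1=O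
Why: Electrophilic aromatic bromination occurs at C8, the most nucleophilic position of ring A, and caps it against self-condensation in both later couplings.

Step 10
Reactants: 16 8-bromo-4β-(2-ethoxyethoxy)-5,7,3′,4′-tetra-O-benzylepicatechin; 15 4β-(benzylsulfanyl)-5,7,3′,4′-tetra-O-benzylepicatechin
Product: 17 [8-bromo-5,7,3′,4′-tetra-O-benzylepicatechin]-(4β→8)-[4β-(benzylsulfanyl)-5,7,3′,4′-tetra-O-benzylepicatechin]
Conditions: BF3·OEt2, 4 Å MS, CH2Cl2, −78 → −30 °C; 15 in 1.5-fold excess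
Reagents that add atoms: none
Why: The hard Lewis acid ionizes only the 4-O-alkyl donor 16 (the thioether of 15 is orthogonal) and C8 of 15 attacks the C4 cation anti to the 3-OH in a Friedel–Crafts-type flavan coupling, which sets the 4β (3,4-trans) interflavan bond.

Step 11
Reactants: 17 bromo-capped dimer thioether
Product: 18 3-O-acetate of both units of 17 (dimer diacetate)
Conditions: Ac2O, pyridine, DMAP (cat.), rt
Reagents that add atoms: acetic anhydride, CC(=O)OC(C)=O
Why: Acetylation masks both 3-OH groups so that the 4-OH of 25 is the only hydroxyl nucleophile in step 18.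

Step 12
Reactants: 19 (+)-epicatechin (ent-epicatechin, 2S,3S)
Product: 20 5,7,3′,4′-tetra-O-benzyl-ent-epicatechin
Conditions: BnBr, K2CO3, DMF, rt
Reagents that add atoms: benzyl bromide, BrCc1ccccc1
Why: Williamson benzylation of the four phenols under carbonate conditions leaves the secondary 3-OH free and does not touch C2 or C3.

Step 13
Reactants: 20 5,7,3′,4′-tetra-O-benzyl-ent-epicatechin
Product: 21 3-O-TBS-5,7,3′,4′-tetra-O-benzyl-ent-epicatechin
Conditions: TBSOTf, 2,6-lutidine, CH2Cl2, 0 °C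
Reagents that add atoms: tert-butyldimethylsilyl triflate, CC(C)(C)[Si](C)(C)OS(=O)(=O)C(F)(F)F
Why: The silyl triflate silylates the hindered axial 3-OH and gives a non-migrating, base-stable cap.

Step 14
Reactants: 21 3-O-TBS-5,7,3′,4′-tetra-O-benzyl-ent-epicatechin
Product: 22 3-O-TBS-5,7,3′,4′-tetra-O-benzyl-ent-epicatechin-4-ol with the 4-OH trans to O3 [(2S,3S,4R)]
Conditions: DDQ, H2O, THF/CH2Cl2, rt
Reagents that add atoms: water, O
Why: DDQ benzylic oxidation at C4 with water as the nucleophile gives the trans 4-ol, whose configuration is irrelevant because C4 becomes a ketone next.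

Step 15
Reactants: 22 trans 4-ol
Product: 23 (2S,3R)-5,7-bis(benzyloxy)-2-[3,4-bis(benzyloxy)phenyl]-3-(tert-butyldimethylsilyloxy)chroman-4-one (2,3-cis)
Conditions: Dess–Martin periodinane, CH2Cl2, rt
Reagents that add atoms: none
Why: Neutral periodinane oxidation of the benzylic alcohol gives the ketone without epimerizing the adjacent C3.

Step 16
Reactants: 23 2,3-cis chroman-4-one
Product: 24 6,8-dibromo derivative of 23
Conditions: NBS (2.2 equiv), CH2Cl2, 0 °C → rt
Reagents that add atoms: N-bromosuccinimide, BrN1C(=O)CCC1=O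
Why: Twofold electrophilic bromination at C6 and C8, each ortho or para to three ring oxygens, removes every nucleophilic C–H of ring A.

Step 17
Reactants: 24 6,8-dibromo ketone
Product: 25 (2S,3S,4S)-6,8-dibromo-5,7-bis(benzyloxy)-2-[3,4-bis(benzyloxy)phenyl]-3-(tert-butyldimethylsilyloxy)chroman-4-ol (all-cis)
Conditions: NaBH4, THF/MeOH, −20 °C
Reagents that add atoms: none
Why: With the 2-aryl group equatorial and the 3-OTBS group axial, hydride attacks the carbonyl axially from the face opposite O3, so the new 4-OH is cis to O3.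

Step 18
Reactants: 18 dimer diacetate; 25 all-cis 4-ol
Product: 26 fully protected trimer (unit 1: 8-bromo and 3-OAc; unit 2: 3-OAc with C4–O–C4 ether; unit 3: 6,8-dibromo and 3-OTBS; twelve benzyl ethers)
Conditions: AgBF4 (2 equiv), 2,6-di-tert-butyl-4-methylpyridine, 4 Å MS, CH2Cl2, −40 → 0 °C, dark; 25 in 2-fold excess
Reagents that add atoms: none
Why: Thiophilic monovalent silver ionizes the C4–S bond under non-acidic conditions and the cation is captured by the 4-OH of 25 anti to the axial 3-OAc (4β, 3,4-trans), while 25 keeps its configuration because its C4–O bond is not broken; this silver-mediated activation of flavan 4-thioethers is a known route to ether-linked flavan dimers.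

Step 19
Reactants: 26 fully protected trimer
Product: 27 trimer with three free 3-OH groups (twelve benzyl ethers and three aryl bromides retained)
Conditions: n-Bu4NF, THF, rt; then NaOMe (cat.), MeOH/THF, rt
Reagents that add atoms: none
Why: Fluoride cleaves the silyl ether and methoxide transesterifies the two acetates, conditions to which the dibenzylic ether, benzyl ethers and aryl bromides are inert.

Step 20
Reactants: 27 benzylated tribromo trimer triol
Product: 28 target, epicatechin-(4β→8)-epicatechin-(4β→O→4)-ent-epicatechin with an all-cis (2S,3S,4S) lower unit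
Conditions: H2 (1 atm), 10% Pd/C, Et3N (3.3 equiv), pyridine (0.5 equiv), THF/MeOH, rt
Reagents that add atoms: none
Why: Amine-moderated Pd/C hydrogenolysis cleaves aryl benzyl ethers and aryl C–Br bonds, whereas a hindered dialkyl benzylic ether such as the C4–O–C4 bridge should react far more slowly, and the amine buffers the HBr set free.

Compound list
1 | 1,3,5-trifluorobenzene | Fc1cc(F)cc(F)c1 | starting material
2 | 1,3-bis(benzyloxy)-5-fluorobenzene | Fc1cc(OCc2ccccc2)cc(OCc2ccccc2)c1 | intermediate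
3 | methyl (R)-glycidate [methyl (2R)-oxirane-2-carboxylate] | COC(=O)[C@H]1CO1 | starting material
4 | [2,4-bis(benzyloxy)-6-fluorophenyl]lithium | [Li]c1c(F)cc(OCc2ccccc2)cc1OCc1ccccc1 | intermediate
5 | [2,4-bis(benzyloxy)-6-fluorophenyl]magnesium bromide | Br[Mg]c1c(F)cc(OCc2ccccc2)cc1OCc1ccccc1 | intermediate
6 | methyl (2R)-3-[2,4-bis(benzyloxy)-6-fluorophenyl]-2-hydroxypropanoate | COC(=O)[C@H](O)Cc1c(F)cc(OCc2ccccc2)cc1OCc1ccccc1 | intermediate
7 | methyl (2R)-3-[2,4-bis(benzyloxy)-6-fluorophenyl]-2-(methoxymethoxy)propanoate | COC(=O)[C@H](OCOC)Cc1c(F)cc(OCc2ccccc2)cc1OCc1ccccc1 | intermediate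
8 | (2R)-3-[2,4-bis(benzyloxy)-6-fluorophenyl]-2-(methoxymethoxy)propanal | O=C[C@H](OCOC)Cc1c(F)cc(OCc2ccccc2)cc1OCc1ccccc1 | intermediate
9 | 4-bromo-1,2-bis(benzyloxy)benzene | Brc1ccc(OCc2ccccc2)c(OCc2ccccc2)c1 | starting material
10 | [3,4-bis(benzyloxy)phenyl]magnesium bromide | Br[Mg]c1ccc(OCc2ccccc2)c(OCc2ccccc2)c1 | intermediate
11 | bromomagnesium (1R,2R)-1-[3,4-bis(benzyloxy)phenyl]-3-[2,4-bis(benzyloxy)-6-fluorophenyl]-2-(methoxymethoxy)propan-1-olate | Br[Mg]O[C@H](c1ccc(OCc2ccccc2)c(OCc2ccccc2)c1)[C@H](OCOC)Cc1c(F)cc(OCc2ccccc2)cc1OCc1ccccc1 | intermediate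
12 | (2R,3R)-5,7-bis(benzyloxy)-2-[3,4-bis(benzyloxy)phenyl]-3-(methoxymethoxy)chromane | c1ccccc1COc1cc(OCc3ccccc3)c2c(c1)O[C@H](c1ccc(OCc3ccccc3)c(OCc3ccccc3)c1)[C@H](OCOC)C2 | intermediate
13 | 5,7,3′,4′-tetra-O-benzyl-(−)-epicatechin (2R,3R) | c1ccccc1COc1cc(OCc3ccccc3)c2c(c1)O[C@H](c1ccc(OCc3ccccc3)c(OCc3ccccc3)c1)[C@H](O)C2 | intermediate
14 | 4β-(2-ethoxyethoxy)-5,7,3′,4′-tetra-O-benzylepicatechin (2R,3R,4S) | c1ccccc1COc1cc(OCc3ccccc3)c2c(c1)O[C@H](c1ccc(OCc3ccccc3)c(OCc3ccccc3)c1)[C@H](O)[C@H]2OCCOCC | intermediate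
15 | 4β-(benzylsulfanyl)-5,7,3′,4′-tetra-O-benzylepicatechin (S trans to 3-OH) | c1ccccc1COc1cc(OCc3ccccc3)c2c(c1)O[C@H](c1ccc(OCc3ccccc3)c(OCc3ccccc3)c1)[C@H](O)[C@H]2SCc1ccccc1 | intermediate
16 | 8-bromo-4β-(2-ethoxyethoxy)-5,7,3′,4′-tetra-O-benzylepicatechin | c1ccccc1COc1cc(OCc3ccccc3)c2c(c1Br)O[C@H](c1ccc(OCc3ccccc3)c(OCc3ccccc3)c1)[C@H](O)[C@H]2OCCOCC | intermediate
17 | [8-bromo-tetra-O-benzylepicatechin]-(4β→8)-[4β-(benzylsulfanyl)-tetra-O-benzylepicatechin] | c1ccccc1COc1cc(OCc3ccccc3)c2c(c1Br)O[C@H](c1ccc(OCc3ccccc3)c(OCc3ccccc3)c1)[C@H](O)[C@H]2c1c(OCc3ccccc3)cc(OCc3ccccc3)c2c1O[C@H](c1ccc(OCc3ccccc3)c(OCc3ccccc3)c1)[C@H](O)[C@H]2SCc1ccccc1 | intermediate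
18 | 3-O-acetate of both units of 17 | c1ccccc1COc1cc(OCc3ccccc3)c2c(c1Br)O[C@H](c1ccc(OCc3ccccc3)c(OCc3ccccc3)c1)[C@H](OC(C)=O)[C@H]2c1c(OCc3ccccc3)cc(OCc3ccccc3)c2c1O[C@H](c1ccc(OCc3ccccc3)c(OCc3ccccc3)c1)[C@H](OC(C)=O)[C@H]2SCc1ccccc1 | intermediate
19 | (+)-epicatechin (ent-epicatechin, 2S,3S) | Oc1cc(O)c2c(c1)O[C@@H](c1ccc(O)c(O)c1)[C@@H](O)C2 | starting material
20 | 5,7,3′,4′-tetra-O-benzyl-ent-epicatechin (2S,3S) | c1ccccc1COc1cc(OCc3ccccc3)c2c(c1)O[C@@H](c1ccc(OCc3ccccc3)c(OCc3ccccc3)c1)[C@@H](O)C2 | intermediate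
21 | 3-O-TBS-5,7,3′,4′-tetra-O-benzyl-ent-epicatechin | c1ccccc1COc1cc(OCc3ccccc3)c2c(c1)O[C@@H](c1ccc(OCc3ccccc3)c(OCc3ccccc3)c1)[C@@H](O[Si](C)(C)C(C)(C)C)C2 | intermediate
22 | 3-O-TBS-tetra-O-benzyl-ent-epicatechin-4-ol, 3,4-trans (2S,3S,4R) | c1ccccc1COc1cc(OCc3ccccc3)c2c(c1)O[C@@H](c1ccc(OCc3ccccc3)c(OCc3ccccc3)c1)[C@@H](O[Si](C)(C)C(C)(C)C)[C@@H]2O | intermediate
23 | (2S,3R)-5,7-bis(benzyloxy)-2-[3,4-bis(benzyloxy)phenyl]-3-(tert-butyldimethylsilyloxy)chroman-4-one (2,3-cis) | c1ccccc1COc1cc(OCc3ccccc3)c2c(c1)O[C@@H](c1ccc(OCc3ccccc3)c(OCc3ccccc3)c1)[C@@H](O[Si](C)(C)C(C)(C)C)C2=O | intermediate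
24 | 6,8-dibromo derivative of 23 | c1ccccc1COc1c(Br)c(OCc3ccccc3)c2c(c1Br)O[C@@H](c1ccc(OCc3ccccc3)c(OCc3ccccc3)c1)[C@@H](O[Si](C)(C)C(C)(C)C)C2=O | intermediate
25 | (2S,3S,4S)-6,8-dibromo-5,7-bis(benzyloxy)-2-[3,4-bis(benzyloxy)phenyl]-3-(tert-butyldimethylsilyloxy)chroman-4-ol (all-cis) | c1ccccc1COc1c(Br)c(OCc3ccccc3)c2c(c1Br)O[C@@H](c1ccc(OCc3ccccc3)c(OCc3ccccc3)c1)[C@@H](O[Si](C)(C)C(C)(C)C)[C@H]2O | intermediate
26 | fully protected trimer (8-Br, 3-OAc / 3-OAc / 6,8-Br2, 3-OTBS; twelve OBn) | c1ccccc1COc1cc(OCc3ccccc3)c2c(c1Br)O[C@H](c1ccc(OCc3ccccc3)c(OCc3ccccc3)c1)[C@H](OC(C)=O)[C@H]2c1c(OCc3ccccc3)cc(OCc3ccccc3)c2c1O[C@H](c1ccc(OCc3ccccc3)c(OCc3ccccc3)c1)[C@H](OC(C)=O)[C@H]2O[C@H]1c2c(OCc3ccccc3)c(Br)c(OCc3ccccc3)c(Br)c2O[C@@H](c2ccc(OCc3ccccc3)c(OCc3ccccc3)c2)[C@H]1O[Si](C)(C)C(C)(C)C | intermediate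
27 | dodeca-O-benzyl tribromo trimer with three free 3-OH groups | c1ccccc1COc1cc(OCc3ccccc3)c2c(c1Br)O[C@H](c1ccc(OCc3ccccc3)c(OCc3ccccc3)c1)[C@H](O)[C@H]2c1c(OCc3ccccc3)cc(OCc3ccccc3)c2c1O[C@H](c1ccc(OCc3ccccc3)c(OCc3ccccc3)c1)[C@H](O)[C@H]2O[C@H]1c2c(OCc3ccccc3)c(Br)c(OCc3ccccc3)c(Br)c2O[C@@H](c2ccc(OCc3ccccc3)c(OCc3ccccc3)c2)[C@H]1O | intermediate
28 | epicatechin-(4β→8)-epicatechin-(4β→O→4)-ent-epicatechin, lower unit all-cis (CNP0310719.1) | Oc1cc(O)c2c(c1)O[C@H](c1ccc(O)c(O)c1)[C@H](O)[C@H]2c1c(O)cc(O)c2c1O[C@H](c1ccc(O)c(O)c1)[C@H](O)[C@H]2O[C@H]1c2c(O)cc(O)cc2O[C@@H](c2ccc(O)c(O)c2)[C@H]1O | target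

Total step count: 20. Longest linear sequence: 13 steps (steps 1–7, 9, 10, 11, 18, 19, 20).

Steps most likely to fail

Step 5. The chelate may control the facial selectivity at C2 only partly, and the magnesium-bound alkoxide may displace fluoride too slowly, so that base degrades unreacted aldehyde before ring closure. The fallback sets out from 8: the Grignard addition is quenched cold to give (2R)-1-[3,4-bis(benzyloxy)phenyl]-3-[2,4-bis(benzyloxy)-6-fluorophenyl]-2-(methoxymethoxy)propan-1-ol as a C1 epimer mixture F1. Dess–Martin oxidation gives the aryl ketone F2. Reduction with K[s-Bu3BH] in THF at −78 °C under Felkin–Anh (non-chelation) control should give the (1R,2R) syn alcohol F3. This purified alcohol is cyclized on its own with KH and 18-crown-6 in DMF, which returns to 12.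

Step 18. The hindered 4-OH of 25 may be outrun by carbon nucleophiles (the free C6 positions of a second molecule of 18), or the crowded cation may decay before the ether forms. The fallback sets out from 25: the silyl ether is removed with n-Bu4NF to give the all-cis 6,8-dibromo-tetra-O-benzyl-ent-epicatechin-3,4-diol F4. Heating with Bu2SnO gives its 3,4-O-dibutylstannylene acetal F5. The activated, more nucleophilic equatorial O4 of the acetal is alkylated by donor 18 under the same AgBF4 conditions, giving the trimer with a free unit-3 3-OH F6. Methanolysis of its two acetates (NaOMe, MeOH) returns to 27.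

Step 20. Hydrogenolytic cleavage of the C4–O–C4 dibenzylic ether may compete with debenzylation once the phenols are free, which would reduce the trimer to its fragments. The fallback sets out from 27 and replaces the metal surface by single-electron reduction: lithium 4,4′-di-tert-butylbiphenylide in THF at −78 °C should cleave the twelve aryl benzyl ethers and the three C–Br bonds, and buffered protonation returns directly to 28 without any new compound (F0).

Further compounds
F1 | step 5 | (2R)-1-[3,4-bis(benzyloxy)phenyl]-3-[2,4-bis(benzyloxy)-6-fluorophenyl]-2-(methoxymethoxy)propan-1-ol, C1 epimer mixture | OC(c1ccc(OCc2ccccc2)c(OCc2ccccc2)c1)[C@H](OCOC)Cc1c(F)cc(OCc2ccccc2)cc1OCc1ccccc1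
F2 | step 5 | (2R)-1-[3,4-bis(benzyloxy)phenyl]-3-[2,4-bis(benzyloxy)-6-fluorophenyl]-2-(methoxymethoxy)propan-1-one | O=C(c1ccc(OCc2ccccc2)c(OCc2ccccc2)c1)[C@H](OCOC)Cc1c(F)cc(OCc2ccccc2)cc1OCc1ccccc1
F3 | step 5 | (1R,2R)-1-[3,4-bis(benzyloxy)phenyl]-3-[2,4-bis(benzyloxy)-6-fluorophenyl]-2-(methoxymethoxy)propan-1-ol | O[C@H](c1ccc(OCc2ccccc2)c(OCc2ccccc2)c1)[C@H](OCOC)Cc1c(F)cc(OCc2ccccc2)cc1OCc1ccccc1
F4 | step 18 | (2S,3S,4S)-6,8-dibromo-5,7-bis(benzyloxy)-2-[3,4-bis(benzyloxy)phenyl]chromane-3,4-diol (all-cis) | c1ccccc1COc1c(Br)c(OCc3ccccc3)c2c(c1Br)O[C@@H](c1ccc(OCc3ccccc3)c(OCc3ccccc3)c1)[C@@H](O)[C@H]2O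
F5 | step 18 | 3,4-O-dibutylstannylene acetal of F4 | c1ccccc1COc1c(Br)c(OCc3ccccc3)c2c(c1Br)O[C@@H](c1ccc(OCc3ccccc3)c(OCc3ccccc3)c1)[C@H]1O[Sn](CCCC)(CCCC)O[C@@H]21
F6 | step 18 | protected trimer as 26 but with a free 3-OH on the lower unit | c1ccccc1COc1cc(OCc3ccccc3)c2c(c1Br)O[C@H](c1ccc(OCc3ccccc3)c(OCc3ccccc3)c1)[C@H](OC(C)=O)[C@H]2c1c(OCc3ccccc3)cc(OCc3ccccc3)c2c1O[C@H](c1ccc(OCc3ccccc3)c(OCc3ccccc3)c1)[C@H](OC(C)=O)[C@H]2O[C@H]1c2c(OCc3ccccc3)c(Br)c(OCc3ccccc3)c(Br)c2O[C@@H](c2ccc(OCc3ccccc3)c(OCc3ccccc3)c2)[C@H]1O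
F0 | step 20 | none | none
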